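1. Dusk's readings stall. Between 8.00 h and 10.0 h its left-handed product gains 1 percentage point, which is within the scatter.

| setting | winter | dusk | autumn | delta | gamma |
|---|---|---|---|---|---|
| left-handed substrate | 0.40 M | 0.40 M | 0.40 M | 0.40 M | 0.40 M |
| right-handed substrate | 0.40 M | 0.40 M | 0.40 M | 0.40 M | 0.40 M |
| partner | 1.5 equiv | 1.5 equiv | 0.75 equiv | 1.50 equiv | 1.50 equiv |
| free catalyst | 1.7 mol% | 3.8 mol% | 2.5 mol% | 2.5 mol% | 2.5 mol% |
| temperature | 70 °C | 88 °C | 70 °C | 100 °C | 75 °C |
| remark | run made earlier | run made earlier | run made earlier |  |  |
| time |  |  |  | 10 h | 10 h |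

| run | time / h | left-handed product / % | right-handed product / % |
|---|---|---|---|
| winter | 6.00 | 5 | 3 |
| winter | 12.0 | 13 | 0 |
| winter | 20.0 | 18 | 2 |
| winter | 25.0 | 14 | 4 |
| dusk | 1.50 | 14 | 0 |
| dusk | 4.00 | 25 | 3 |
| dusk | 8.00 | 33 | 4 |
| dusk | 10.0 | 34 | 3 |
| autumn | 6.00 | 5 | 1 |
| autumn | 12.0 | 8 | 2 |
| autumn | 20.0 | 14 | 5 |
| autumn | 25.0 | 17 | 4 |

(standard deviation of a reading: 1.5 percentage points)

- the best flask by excess of left-handed product over right-handed product; "all alike" if 1.5 percentage points covers them all (delta / gamma / all alike)
- excess of left-handed product over right-handed product at the end, delta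
- excess of left-handed product over right-handed product at the end, gamma

- free catalyst is single-handed; left-handed substrate and right-handed substrate are mirror images of each other, charged as a racemate, each of them at the stated concentration
- an excess is the difference of the two amounts in percent of their sum
- an excess is below zero if the other one leads

2. We take the loss of left-handed substrate as first order, with a rate constant k that decays at d as the catalyst is lost. Let B = ln[c(left-handed substrate) charged / c(left-handed substrate) present]. Integration gives B = (k/d)(1 − e^(−dt)), so B levels off at k/d, and k scales with loading.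

3. First way: the last dusk reading leaves a fraction 0.320 of that substrate, so B = 1.14. This is the catalyst's budget: the B that a loading buys before it stops, in proportion to that loading.

4. Second way: doubling the time multiplies B by one plus e^(−dt). Dusk's readings at 4.00 h and 8.00 h then give a limit of 1.56. The two ways part, and moving the later reading by 1.5 points either way swings the second from 1.23 to 2.23. That way magnifies scatter, yet even its low end stands above the first, which is read at 10.0 h and under this form is a floor on the limit. We keep the first, knowing it may run low.

5. We assume that temperature and partner leave the budget unchanged. Delta's loading then buys B = 0.750, which gives 26.4% left-handed product.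

6. Dusk's last two readings give a scattered reading of the selectivity factor, the ratio of the two substrates' B values, of 15.3. Carrying that reading unchanged to delta, we put delta's excess at 83.4%. The last two readings of winter and autumn, both at 70 °C, pool to an excess of 61.5%, which we take as our figure for gamma, so we pick delta.

7. The forecast also picks delta, with 84% (70% to 93%) for delta and 69% (58% to 79%) for gamma, a figure above ours, holding that selectivity “apparently rises with temperature”.

8. The flask gives delta: 79.9% for delta and 70.4% for gamma.

    free catalyst + left-handed substrate ⇌ catalyst intermediate A (K = 3.20 L mol⁻¹, k = 0.648 L mol⁻¹ s⁻¹, Ea = 73.0 kJ mol⁻¹, ΔH = 1.00 kJ mol⁻¹)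
    free catalyst + right-handed substrate ⇌ catalyst intermediate B (K = 3.99 L mol⁻¹, k = 4.11 L mol⁻¹ s⁻¹, Ea = 46.0 kJ mol⁻¹, ΔH = −42.0 kJ mol⁻¹)
    partner + catalyst intermediate A → free catalyst + left-handed product (k = 0.0235 L mol⁻¹ s⁻¹, Ea = 55.0 kJ mol⁻¹)
    partner + free catalyst → spent catalyst A (k = 9.01 × 10⁻⁴ L mol⁻¹ s⁻¹, Ea = 77.0 kJ mol⁻¹)
    partner + catalyst intermediate B → free catalyst + right-handed product (k = 0.00145 L mol⁻¹ s⁻¹, Ea = 74.0 kJ mol⁻¹)
    2 free catalyst → spent catalyst B (k = 0.00586 L mol⁻¹ s⁻¹, Ea = 59.0 kJ mol⁻¹)
    (constants at 100 °C)

Delta keeps 47% of its left-handed substrate at 10.0 h, and the budget gave 47.3%. Its left-handed product stands at 26.3% against our 26.4%. Now raise delta's partner to 2.50 equiv. Our budget holds no term in partner, so for that flask it again gives 47.3% of the left-handed substrate left and 26.4% left-handed product. That flask ends with 48% of the left-handed substrate left and 26.1% left-handed product.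

The numbers in the tables are simulated with constants of no real substance.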